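## Retrosynthetic overview

1. The last bond made is C6 (ring A) to the two-carbon unit. The dione does not come from a deoxybenzoin or a diarylalkyne. Unprotected 4-hydroxyphenylglyoxal brings in ring B and both carbons, attacks the only free aromatic C–H of the finished chromenol, and the benzoin is oxidised in the same flask.
2. The C8 prenyl group comes from a para-Claisen–Cope shift of the 5-O-prenyl ether (O5 → C6 → C8). This also frees the 5-OH that steers the final coupling.
3. The pyran ring (ring C) comes from alkenyl Grignard addition to a salicylaldehyde, dehydration to an ortho-quinone methide, and oxa-6π closure on the single free OH.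
4. The oxygen pattern comes from two chelation-controlled O-alkylations of symmetric phloroglucinaldehyde: 4-OMe first, then one of the two equivalent ortho OH groups.
5. Ring order: rings A and B are bought. Ring C is the only ring formed (step 3), before the prenyl shift and before ring B is attached. There are no protecting-group steps.

Assumption: the SMILES holds no stereocentre and no E/Z-defined alkene. The target is therefore achiral and needs no enantiocontrol. The sp3 centres that appear on the way are racemic and are erased.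

## Route

Step 1
Reactants: 1 2,4,6-trihydroxybenzaldehyde; 2 dimethyl sulfate
Product: 3 2,6-dihydroxy-4-methoxybenzaldehyde
Conditions: Me2SO4 (1.0 equiv), K2CO3 (1.0 equiv), acetone, reflux, 3 h
Reagents that add atoms: dimethyl sulfate, COS(=O)(=O)OC
Why: Williamson O-methylation in which both ortho OH groups are hydrogen-bonded to the formyl group, so the para OH, the most acidic and the only free one, reacts first under one equivalent of base and electrophile.

Step 2
Reactants: 3 2,6-dihydroxy-4-methoxybenzaldehyde; 4 prenyl bromide (1-bromo-3-methylbut-2-ene)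
Product: 5 2-hydroxy-4-methoxy-6-[(3-methylbut-2-en-1-yl)oxy]benzaldehyde
Conditions: prenyl bromide (1.05 equiv), K2CO3 (1.1 equiv), acetone, 50 °C, 6 h
Reagents that add atoms: prenyl bromide, CC(C)=CCBr
Why: Williamson O-alkylation of a symmetric substrate, so either OH gives the same product, and the remaining OH is locked in the aldehyde chelate, which stops the reaction at the mono-ether.

Step 3
Reactants: 5 2-hydroxy-4-methoxy-6-[(3-methylbut-2-en-1-yl)oxy]benzaldehyde; 6 2-methylprop-1-enylmagnesium bromide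
Product: 9 7-methoxy-2,2-dimethyl-5-[(3-methylbut-2-en-1-yl)oxy]-2H-chromene, via allylic alcohol 7 (not isolated), via ortho-quinone methide 8 (not isolated)
Conditions: 6 (2.5 equiv, 0.5 M in THF), THF, 0 °C to rt; sat. aq NH4Cl; crude in toluene, 110 °C, 2 h
Reagents that add atoms: 2-methylprop-1-enylmagnesium bromide, CC(C)=C[Mg]Br
Why: Grignard 1,2-addition to the magnesium-chelated salicylaldehyde gives a trioxygenated benzylic-allylic carbinol that loses water on warming to the ortho-quinone methide, which closes by oxa-6π electrocyclisation on the only free oxygen, so one chromene regioisomer forms and the racemic carbinol centre is erased.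

Step 4
Reactants: 9 7-methoxy-2,2-dimethyl-5-[(3-methylbut-2-en-1-yl)oxy]-2H-chromene; 10 N,O-bis(trimethylsilyl)acetamide (BSA)
Product: 14 7-methoxy-2,2-dimethyl-8-(3-methylbut-2-en-1-yl)-2H-chromen-5-ol, via ortho-dienone 11 (not isolated), via para-dienone 12 (not isolated), via trimethylsilyl ether 13 (not isolated)
Conditions: BSA (2 equiv), PhNEt2, 200 °C, sealed tube, 3 h; then K2CO3 (10 mol %), MeOH, rt, 30 min
Reagents that add atoms: none
Why: Aromatic Claisen rearrangement to C6 gives a crowded ortho-dienone, squeezed between C5=O and the C7 methoxy group, that undergoes Cope rearrangement to C8 faster than it enolises (para-Claisen–Cope, two allyl inversions, so a normal prenyl group arrives), while BSA caps the freed 5-OH at once so that thermal retro-6π opening of the pyran cannot re-close on the other oxygen.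

Step 5
Reactants: 14 7-methoxy-2,2-dimethyl-8-(3-methylbut-2-en-1-yl)-2H-chromen-5-ol; 15 4-hydroxyphenylglyoxal hydrate
Product: 17 1-[5-hydroxy-7-methoxy-2,2-dimethyl-8-(3-methylbut-2-en-1-yl)-2H-chromen-6-yl]-2-(4-hydroxyphenyl)ethane-1,2-dione (target), via benzoin 16 (not isolated)
Conditions: 15 (1.3 equiv), Et3N (50 mol %), THF, N2, 35 °C, 36 h; aq NH4Cl wash; crude in CH2Cl2, activated MnO2 (10 equiv), rt, 4 h
Reagents that add atoms: 4-hydroxyphenylglyoxal hydrate, OC(O)C(=O)c1ccc(O)cc1
Why: Proposed new method: the amine-hydrogen-bonded phenol attacks the free aldehyde of the glyoxal through its only unsubstituted ring carbon (C6, ortho to OH, pushed by three oxygen donors), as in the known amine-catalysed ortho-Friedel–Crafts hydroxyalkylation of activated phenols by arylglyoxal hydrates and the guaiacol/glyoxylic acid mandelate process, the α-acyl group disfavours ionisation to a quinone methide so the reaction stops at the benzoin, and every tautomer at that oxidation level (benzoin, iso-benzoin, enediol, cyclic hemiketal) is funnelled by the MnO2 benzoin-to-benzil oxidation to the same chelated dione, which erases the racemic carbinol centre.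

## Compound list

1 | 2,4,6-trihydroxybenzaldehyde | O=Cc1c(O)cc(O)cc1O | starting material
2 | dimethyl sulfate | COS(=O)(=O)OC | starting material
3 | 2,6-dihydroxy-4-methoxybenzaldehyde | COc1cc(O)c(C=O)c(O)c1 | intermediate
4 | prenyl bromide (1-bromo-3-methylbut-2-ene) | CC(C)=CCBr | starting material
5 | 2-hydroxy-4-methoxy-6-[(3-methylbut-2-en-1-yl)oxy]benzaldehyde | COc1cc(O)c(C=O)c(OCC=C(C)C)c1 | intermediate
6 | 2-methylprop-1-enylmagnesium bromide | CC(C)=C[Mg]Br | starting material
7 | 2-(1-hydroxy-3-methylbut-2-en-1-yl)-5-methoxy-3-[(3-methylbut-2-en-1-yl)oxy]phenol (racemic) | COc1cc(O)c(C(O)C=C(C)C)c(OCC=C(C)C)c1 | intermediate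
8 | 3-methoxy-6-(3-methylbut-2-en-1-ylidene)-5-[(3-methylbut-2-en-1-yl)oxy]cyclohexa-2,4-dien-1-one (ortho-quinone methide) | COC1=CC(=O)C(=CC=C(C)C)C(OCC=C(C)C)=C1 | intermediate
9 | 7-methoxy-2,2-dimethyl-5-[(3-methylbut-2-en-1-yl)oxy]-2H-chromene | COc1cc(OCC=C(C)C)c2C=CC(C)(C)Oc2c1 | intermediate
10 | N,O-bis(trimethylsilyl)acetamide | CC(=N[Si](C)(C)C)O[Si](C)(C)C | starting material
11 | 7-methoxy-2,2-dimethyl-6-(2-methylbut-3-en-2-yl)-2H-chromen-5(6H)-one (ortho-dienone, racemic) | O=C1C(C(C)(C)C=C)C(OC)=CC2=C1C=CC(C)(C)O2 | intermediate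
12 | 7-methoxy-2,2-dimethyl-8-(3-methylbut-2-en-1-yl)-2H-chromen-5(8H)-one (para-dienone, racemic) | O=C1C=C(OC)C(CC=C(C)C)C2=C1C=CC(C)(C)O2 | intermediate
13 | 7-methoxy-2,2-dimethyl-8-(3-methylbut-2-en-1-yl)-5-(trimethylsilyloxy)-2H-chromene | COc1cc(O[Si](C)(C)C)c2C=CC(C)(C)Oc2c1CC=C(C)C | intermediate
14 | 7-methoxy-2,2-dimethyl-8-(3-methylbut-2-en-1-yl)-2H-chromen-5-ol | COc1cc(O)c2C=CC(C)(C)Oc2c1CC=C(C)C | intermediate
15 | 4-hydroxyphenylglyoxal hydrate (2,2-dihydroxy-1-(4-hydroxyphenyl)ethanone) | OC(O)C(=O)c1ccc(O)cc1 | starting material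
16 | 2-hydroxy-2-[5-hydroxy-7-methoxy-2,2-dimethyl-8-(3-methylbut-2-en-1-yl)-2H-chromen-6-yl]-1-(4-hydroxyphenyl)ethanone (benzoin, racemic) | COc1c(CC=C(C)C)c2OC(C)(C)C=Cc2c(O)c1C(O)C(=O)c1ccc(O)cc1 | intermediate
17 | 1-[5-hydroxy-7-methoxy-2,2-dimethyl-8-(3-methylbut-2-en-1-yl)-2H-chromen-6-yl]-2-(4-hydroxyphenyl)ethane-1,2-dione (achiral) | COc1c(CC=C(C)C)c2c(c(O)c1C(=O)C(=O)c1ccc(O)cc1)C=CC(C)(C)O2 | target

## Step count and risks

Total step count: 5. Longest linear sequence: 5 (1 → 3 → 5 → 9 → 14 → 17).

**Most likely to fail, first: step 5.**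
- The acidic 4-OH of 15 can tie up the amine and weaken the electrophile.
- The benzoin can go on to a 2,2-diaryl ketone.
- MnO2 can attack the electron-rich ring.

The fallback sets out from 14 and comes back at 17. It replaces the neutral C–H coupling with an anionic oxalyl-linchpin union. MOMCl/iPr2NEt (CH2Cl2, 0 °C) turns 14 into the methoxymethyl ether F1. n-BuLi (THF, 0 °C) removes its only aromatic hydrogen, which is flanked by OMOM and OMe (directed ortho-metalation), to give the 6-lithio chromene F2. This is added at −78 °C to commercial 1,4-dimethylpiperazine-2,3-dione and gives the stable tetrahedral lithium mono-adduct F3. Next, 4-(methoxymethoxy)phenyllithium F4 is made from 1-bromo-4-(methoxymethoxy)benzene and n-BuLi at −78 °C. It is added to the same flask and gives the dilithium bis-adduct F5. Quenching with aqueous HCl collapses both hemiaminals to the bis-MOM benzil F6. HCl in MeOH at 40 °C then removes both acetals and gives 17.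

**Second: step 4.**
- The ortho-dienone may enolise to the 6-(1,1-dimethylallyl) isomer.
- Isoprene may be lost.
- Any unsilylated 5-OH allows retro-6π scrambling of the pyran at 200 °C.

The fallback sets out from 3 and comes back at 14. It places the prenyl group by directed metalation instead of by sigmatropy, and no free phenol is ever heated. TIPSCl/imidazole (DMF, rt) gives 2-hydroxy-4-methoxy-6-(triisopropylsilyloxy)benzaldehyde F7. Grignard reagent 6 (THF, 0 °C, where the bulky silyl group does not migrate) gives the silyl allylic alcohol F8. In refluxing toluene this loses water to the silyloxy ortho-quinone methide F9, which closes to 7-methoxy-2,2-dimethyl-5-(triisopropylsilyloxy)-2H-chromene F10. n-BuLi/TMEDA (Et2O, 0 °C) lithiates C8, which lies between OMe and the pyran oxygen, while the bulky, non-coordinating OTIPS group shields C6. This gives the 8-lithio chromene F11. Prenyl bromide 4 (−78 °C to rt) gives the 8-prenyl silyl ether F12, and TBAF (THF, 0 °C) gives 14.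

**Third: step 3.**
- The hindered, electron-rich, chelated aldehyde may add the alkenyl Grignard reagent sluggishly.
- Carbinol 7 may oligomerise through 8.

The fallback sets out from 5 and comes back at 9, passing through 8. It builds the same carbon chain from the other end. Claisen–Schmidt condensation with acetone (aq NaOH, acetone, rt) gives the (E)-enone F13. MeLi (3 equiv, THF, −78 °C) adds 1,2 to give the tertiary allylic alcohol F14. PPTS (5 mol %, toluene, 60 °C) ionises it to the protonated form of 8, which loses a proton and electrocyclises to 9.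

## Further compounds

F1 | step 5 | 7-methoxy-5-(methoxymethoxy)-2,2-dimethyl-8-(3-methylbut-2-en-1-yl)-2H-chromene | COCOc1cc(OC)c(CC=C(C)C)c2OC(C)(C)C=Cc12
F2 | step 5 | 6-lithio derivative of F1 | COCOc1c([Li])c(OC)c(CC=C(C)C)c2OC(C)(C)C=Cc12
F3 | step 5 | lithium 2-[7-methoxy-5-(methoxymethoxy)-2,2-dimethyl-8-prenyl-2H-chromen-6-yl]-1,4-dimethyl-3-oxopiperazin-2-olate (racemic) | [Li+].[O-]C1(N(C)CCN(C)C1=O)c1c(OCOC)c2C=CC(C)(C)Oc2c(CC=C(C)C)c1OC
F4 | step 5 | 4-(methoxymethoxy)phenyllithium | [Li]c1ccc(OCOC)cc1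
F5 | step 5 | dilithium 2-[4-(methoxymethoxy)phenyl]-3-[7-methoxy-5-(methoxymethoxy)-2,2-dimethyl-8-prenyl-2H-chromen-6-yl]-1,4-dimethylpiperazine-2,3-diolate (diastereomer mixture, racemic) | [Li+].[Li+].[O-]C1(c2ccc(OCOC)cc2)N(C)CCN(C)C1([O-])c1c(OCOC)c2C=CC(C)(C)Oc2c(CC=C(C)C)c1OC
F6 | step 5 | 1-[7-methoxy-5-(methoxymethoxy)-2,2-dimethyl-8-prenyl-2H-chromen-6-yl]-2-[4-(methoxymethoxy)phenyl]ethane-1,2-dione | COCOc1ccc(cc1)C(=O)C(=O)c1c(OCOC)c2C=CC(C)(C)Oc2c(CC=C(C)C)c1OC
F7 | step 4 | 2-hydroxy-4-methoxy-6-(triisopropylsilyloxy)benzaldehyde | COc1cc(O)c(C=O)c(O[Si](C(C)C)(C(C)C)C(C)C)c1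
F8 | step 4 | 2-(1-hydroxy-3-methylbut-2-en-1-yl)-5-methoxy-3-(triisopropylsilyloxy)phenol (racemic) | COc1cc(O)c(C(O)C=C(C)C)c(O[Si](C(C)C)(C(C)C)C(C)C)c1
F9 | step 4 | 3-methoxy-6-(3-methylbut-2-en-1-ylidene)-5-(triisopropylsilyloxy)cyclohexa-2,4-dien-1-one | COC1=CC(=O)C(=CC=C(C)C)C(O[Si](C(C)C)(C(C)C)C(C)C)=C1
F10 | step 4 | 7-methoxy-2,2-dimethyl-5-(triisopropylsilyloxy)-2H-chromene | COc1cc(O[Si](C(C)C)(C(C)C)C(C)C)c2C=CC(C)(C)Oc2c1
F11 | step 4 | 8-lithio derivative of F10 | COc1cc(O[Si](C(C)C)(C(C)C)C(C)C)c2C=CC(C)(C)Oc2c1[Li]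
F12 | step 4 | 7-methoxy-2,2-dimethyl-8-(3-methylbut-2-en-1-yl)-5-(triisopropylsilyloxy)-2H-chromene | COc1cc(O[Si](C(C)C)(C(C)C)C(C)C)c2C=CC(C)(C)Oc2c1CC=C(C)C
F13 | step 3 | (E)-4-{2-hydroxy-4-methoxy-6-[(3-methylbut-2-en-1-yl)oxy]phenyl}but-3-en-2-one | COc1cc(O)c(/C=C/C(C)=O)c(OCC=C(C)C)c1
F14 | step 3 | 2-[(E)-3-hydroxy-3-methylbut-1-en-1-yl]-5-methoxy-3-[(3-methylbut-2-en-1-yl)oxy]phenol | COc1cc(O)c(/C=C/C(C)(C)O)c(OCC=C(C)C)c1
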